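**Plan**
Retrosynthesis: with both phenols masked as MOM ethers, the exocyclic C3=CH–aryl bond is cut first (aldol condensation with the syringaldehyde MOM ether), then the ring bond C3–C4 of the oxolan-2-one (carbenoid C–H insertion), then the ester bond O1–C2 (acylation of a 3-arylpropanol).
Enabling feature: C4 of the lactone is a CH lying between the ring C5H2–O1 and the benzylic CH2, so in the open-chain ester it is the methylene β to the ester oxygen, five atoms from a carbenoid at C3.
Forward: dihydroconiferyl alcohol is MOM-protected, esterified with bromoacetyl bromide and turned into the diazoacetate; the only ring, the five-membered lactone, closes in step 4; the arylidene arm is then joined at C3 and both MOM groups come off last.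
Stereochemistry: the single stereocentre C4 (R) comes from the chiral catalyst Rh2(4R-MPPIM)4, which picks one of two enantiotopic hydrogens; the E double bond comes from a base-mediated elimination that leads to the more stable conjugated isomer.

Key step: step 4

Remark on the chemistry: MPPIM is the carboxamidate of methyl 1-(3-phenylpropanoyl)-2-oxoimidazolidine-4-carboxylate. The 4R ligand hand is assumed to deliver the R lactone; should the sense prove opposite for this substrate, the 4S catalyst is used with no other change.

**Route**

Step 1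
Reactants: 1 3-(4-hydroxy-3-methoxyphenyl)propan-1-ol
Product: 2 3-[3-methoxy-4-(methoxymethoxy)phenyl]propan-1-ol
Conditions: MOMCl, K2CO3, acetone, 0 °C → rt
Reagents that add atoms: chloromethyl methyl ether (MOMCl), COCCl
Why: Williamson-type O-alkylation in which K2CO3 deprotonates only the phenol, so the phenoxide displaces chloride from the chloromethyl ether while the far less acidic primary alcohol stays free.

Step 2
Reactants: 2 3-[3-methoxy-4-(methoxymethoxy)phenyl]propan-1-ol; 3 bromoacetyl bromide
Product: 4 3-[3-methoxy-4-(methoxymethoxy)phenyl]propyl 2-bromoacetate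
Conditions: NaHCO3, MeCN, 0 °C → rt
Reagents that add atoms: none
Why: O-acylation (nucleophilic acyl substitution) at the acyl bromide, which is far more electrophilic than the alkyl bromide end, with NaHCO3 taking up HBr so that the MOM acetal survives.

Step 3
Reactants: 4 3-[3-methoxy-4-(methoxymethoxy)phenyl]propyl 2-bromoacetate
Product: 7 3-[3-methoxy-4-(methoxymethoxy)phenyl]propyl 2-diazoacetate, via alkylated ditosylhydrazide 5 (not isolated), via glyoxylate tosylhydrazone 6 (not isolated)
Conditions: TsNHNHTs, DBU, THF, 0 °C
Reagents that add atoms: N,N'-ditosylhydrazine, Cc1ccc(cc1)S(=O)(=O)NNS(=O)(=O)c1ccc(C)cc1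
Why: Diazo ester synthesis from a bromoacetate, in which N-alkylation of the hydrazide gives 5, DBU-induced loss of one sulfinate gives tosylhydrazone 6, and a Bamford–Stevens-type loss of the second sulfinate gives the diazo compound at 0 °C without touching the ester or the MOM ether.

Step 4
Reactants: 7 3-[3-methoxy-4-(methoxymethoxy)phenyl]propyl 2-diazoacetate
Product: 8 (4R)-4-{[3-methoxy-4-(methoxymethoxy)phenyl]methyl}oxolan-2-one
Conditions: Rh2(4R-MPPIM)4 (1 mol %), CH2Cl2, reflux, slow addition of 7
Reagents that add atoms: none
Why: Rh2(4R-MPPIM)4, a dimer of divalent rhodium bridged by four chiral imidazolidinone carboxamidates, takes up the diazo carbon of 7, nitrogen leaves, and the electrophilic rhodium carbenoid (the future C3) inserts into a C–H bond of the homobenzylic methylene (the future C4) through a concerted three-centre transition state that releases the catalyst. The closest known reaction type is the enantioselective intramolecular C–H insertion of 3-arylpropyl diazoacetates under chiral dirhodium carboxamidate catalysis, which gives 4-benzyl-substituted oxolan-2-ones. The oxolan-2-one ring closes by a 1,5-insertion: the carbenoid carbon and the C–H carbon are joined across the C2(=O)–O1–C5 tether, so the new C3–C4 bond completes a five-membered ring. The C4 stereocentre is under catalyst control, because the ester-bearing ligands around the carbenoid allow only one of the two enantiotopic hydrogens of that methylene to reach the carbenoid carbon, and the 4R hand is the one expected to give the R lactone. The step needs site selectivity for five-membered closure over four-membered closure at O–CH2, six-membered closure at the benzylic CH2 and addition to the electron-rich arene, and chemoselectivity over carbene dimerisation; the geometric preference for 1,5-insertion, the low electrophilicity of carboxamidate carbenoids, the slow addition of 7 and the capped phenol (no O–H insertion) should secure it.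

Step 5
Reactants: 9 4-hydroxy-3,5-dimethoxybenzaldehyde (syringaldehyde)
Product: 10 3,5-dimethoxy-4-(methoxymethoxy)benzaldehyde
Conditions: MOMCl, i-Pr2NEt, CH2Cl2, 0 °C → rt
Reagents that add atoms: chloromethyl methyl ether (MOMCl), COCCl
Why: O-alkylation of the acidic, flanked phenol by the reactive chloromethyl ether under amine base, to which the aldehyde is inert.

Step 6
Reactants: 8 (4R)-4-{[3-methoxy-4-(methoxymethoxy)phenyl]methyl}oxolan-2-one; 10 3,5-dimethoxy-4-(methoxymethoxy)benzaldehyde
Product: 12 (3S,4R)-3-{[3,5-dimethoxy-4-(methoxymethoxy)phenyl](hydroxy)methyl}-4-{[3-methoxy-4-(methoxymethoxy)phenyl]methyl}oxolan-2-one (both carbinol epimers), via lithium enolate 11 (not isolated)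
Conditions: LiN(i-Pr)2, THF, −78 °C; then 10, −78 °C; AcOH quench
Reagents that add atoms: none
Why: Directed aldol addition of a lithium lactone enolate to a non-enolisable aldehyde, in which the electrophile approaches C3 anti to the C4 benzyl group (3,4-trans by substrate control); the carbinol centre is not controlled and need not be, since it becomes sp2 in step 7, and C4 is not acidic and stays R.

Step 7
Reactants: 12 (3S,4R)-3-{[3,5-dimethoxy-4-(methoxymethoxy)phenyl](hydroxy)methyl}-4-{[3-methoxy-4-(methoxymethoxy)phenyl]methyl}oxolan-2-one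
Product: 14 (3E,4R)-3-{[3,5-dimethoxy-4-(methoxymethoxy)phenyl]methylidene}-4-{[3-methoxy-4-(methoxymethoxy)phenyl]methyl}oxolan-2-one, via aldol acetate 13 (not isolated)
Conditions: Ac2O, Et3N, DMAP (cat.), CH2Cl2, 0 °C → rt; then DBU, rt
Reagents that add atoms: none
Why: Acetylation followed by E1cB elimination, in which DBU removes the acidic C3 proton of 13 and the enolate expels acetate, so both carbinol epimers should converge on the conjugated alkene with the aryl group anti to the lactone carbonyl (E) as the more stable geometry; the C3 centre is erased by design and C4 should be untouched if contact with DBU is kept short.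

Step 8
Reactants: 14 (3E,4R)-3-{[3,5-dimethoxy-4-(methoxymethoxy)phenyl]methylidene}-4-{[3-methoxy-4-(methoxymethoxy)phenyl]methyl}oxolan-2-one
Product: 15 (3E,4R)-3-[(4-hydroxy-3,5-dimethoxyphenyl)methylidene]-4-[(4-hydroxy-3-methoxyphenyl)methyl]oxolan-2-one
Conditions: HCl (2 M in MeOH), THF, rt → 40 °C
Reagents that add atoms: none
Why: Acid-catalysed acetal exchange with methanol cleaves both aryl MOM ethers as dimethoxymethane, and dilute acid near room temperature should leave the lactone, the conjugated E alkene and the C4 stereocentre alone.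

**Compound list**
1 | 3-(4-hydroxy-3-methoxyphenyl)propan-1-ol | COc1cc(CCCO)ccc1O | starting material
2 | 3-[3-methoxy-4-(methoxymethoxy)phenyl]propan-1-ol | COc1cc(CCCO)ccc1OCOC | intermediate
3 | bromoacetyl bromide | BrCC(Br)=O | starting material
4 | 3-[3-methoxy-4-(methoxymethoxy)phenyl]propyl 2-bromoacetate | COc1cc(CCCOC(=O)CBr)ccc1OCOC | intermediate
5 | 3-[3-methoxy-4-(methoxymethoxy)phenyl]propyl 2-[1,2-bis(4-methylbenzenesulfonyl)hydrazin-1-yl]acetate (formed in situ) | COc1cc(CCCOC(=O)CN(NS(=O)(=O)c2ccc(C)cc2)S(=O)(=O)c2ccc(C)cc2)ccc1OCOC | intermediate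
6 | 3-[3-methoxy-4-(methoxymethoxy)phenyl]propyl (2E)-2-[2-(4-methylbenzenesulfonyl)hydrazin-1-ylidene]acetate (formed in situ) | COc1cc(CCCOC(=O)/C=N/NS(=O)(=O)c2ccc(C)cc2)ccc1OCOC | intermediate
7 | 3-[3-methoxy-4-(methoxymethoxy)phenyl]propyl 2-diazoacetate | COc1cc(CCCOC(=O)C=[N+]=[N-])ccc1OCOC | intermediate
8 | (4R)-4-{[3-methoxy-4-(methoxymethoxy)phenyl]methyl}oxolan-2-one | COc1cc(C[C@H]2COC(=O)C2)ccc1OCOC | intermediate
9 | 4-hydroxy-3,5-dimethoxybenzaldehyde (syringaldehyde) | COc1cc(C=O)cc(OC)c1O | starting material
10 | 3,5-dimethoxy-4-(methoxymethoxy)benzaldehyde | COc1cc(C=O)cc(OC)c1OCOC | intermediate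
11 | lithium (4R)-4-{[3-methoxy-4-(methoxymethoxy)phenyl]methyl}-4,5-dihydrofuran-2-olate (lithium enolate of 8, formed in situ) | [Li+].COc1cc(C[C@H]2COC([O-])=C2)ccc1OCOC | intermediate
12 | (3S,4R)-3-{[3,5-dimethoxy-4-(methoxymethoxy)phenyl](hydroxy)methyl}-4-{[3-methoxy-4-(methoxymethoxy)phenyl]methyl}oxolan-2-one (both carbinol epimers) | COc1cc(C[C@H]2COC(=O)[C@@H]2C(O)c2cc(OC)c(OCOC)c(OC)c2)ccc1OCOC | intermediate
13 | [3,5-dimethoxy-4-(methoxymethoxy)phenyl][(3S,4R)-4-{[3-methoxy-4-(methoxymethoxy)phenyl]methyl}-2-oxooxolan-3-yl]methyl acetate (both epimers, formed in situ) | COc1cc(C[C@H]2COC(=O)[C@@H]2C(OC(C)=O)c2cc(OC)c(OCOC)c(OC)c2)ccc1OCOC | intermediate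
14 | (3E,4R)-3-{[3,5-dimethoxy-4-(methoxymethoxy)phenyl]methylidene}-4-{[3-methoxy-4-(methoxymethoxy)phenyl]methyl}oxolan-2-one | COc1cc(C[C@H]2COC(=O)/C2=C/c2cc(OC)c(OCOC)c(OC)c2)ccc1OCOC | intermediate
15 | (3E,4R)-3-[(4-hydroxy-3,5-dimethoxyphenyl)methylidene]-4-[(4-hydroxy-3-methoxyphenyl)methyl]oxolan-2-one | COc1cc(C[C@H]2COC(=O)/C2=C/c2cc(OC)c(O)c(OC)c2)ccc1O | target

**Step count**
Total steps: 8. Longest linear sequence: 7 steps (steps 1, 2, 3, 4, 6, 7 and 8); step 5 is a one-step side branch.

**Steps most likely to fail**

Risk A, step 4. The catalyst may discriminate the two enantiotopic hydrogens incompletely, insertion may stray to the benzylic or the O-adjacent methylene, and carbene dimerisation may take over if the diazo ester accumulates. The fallback sets out from alcohol 2, comes back at lactone 8 and takes the stereocentre from an auxiliary instead of a catalyst. Alcohol 2 would be oxidised with TEMPO and PhI(OAc)2 in aqueous MeCN to 3-[3-methoxy-4-(methoxymethoxy)phenyl]propanoic acid F1. Its pivaloyl mixed anhydride (t-BuCOCl, Et3N, LiCl, THF) would acylate (S)-4-benzyl-1,3-oxazolidin-2-one to give (4S)-4-benzyl-3-{3-[3-methoxy-4-(methoxymethoxy)phenyl]propanoyl}-1,3-oxazolidin-2-one F2. Evans alkylation of the sodium Z-enolate (NaN(SiMe3)2, THF, −78 °C) with tert-butyl bromoacetate, anti to the benzyl group of the auxiliary, should give tert-butyl (3R)-4-[(4S)-4-benzyl-2-oxo-1,3-oxazolidin-3-yl]-3-{[3-methoxy-4-(methoxymethoxy)phenyl]methyl}-4-oxobutanoate F3. LiBH4 in wet THF would remove the auxiliary reductively to give tert-butyl (3R)-3-(hydroxymethyl)-4-[3-methoxy-4-(methoxymethoxy)phenyl]butanoate F4. Warming F4 with catalytic pyridinium p-toluenesulfonate in toluene would close the lactone with loss of 2-methylpropene and return to 8.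

Risk B, step 7. The elimination may give some Z isomer beside E, prolonged exposure to DBU may move the double bond into the ring through deprotonation at C4 and so erode the enantiomeric purity, and 12 may revert by retro-aldol cleavage before it is acylated. The fallback sets out from lactone 8 and comes back at 14. Lactone 8 would be treated with LiN(i-Pr)2 (2.2 equiv) and diethyl chlorophosphate, by enol phosphate formation and base-induced 1,3-shift of phosphorus from oxygen to carbon, to give diethyl [(4S)-4-{[3-methoxy-4-(methoxymethoxy)phenyl]methyl}-2-oxooxolan-3-yl]phosphonate F5 (C3 epimers; the C4 descriptor changes only because phosphorus raises the rank of C3, the spatial arrangement is that of 8). A Horner–Wadsworth–Emmons reaction of its potassium salt (KOt-Bu, THF, 0 °C) with aldehyde 10 would then give 14 in one olefination. No β-leaving group sits under amine base on this path, and step 6 becomes unnecessary as well.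

Risk C, step 3. N-Alkylation of the hydrazide may lag behind base-induced decomposition of the bromoacetate, and the diazo ester may be lost on acidic silica during purification. The fallback sets out from alcohol 2 and comes back at diazoacetate 7. Alcohol 2 would be heated with 2,2,6-trimethyl-4H-1,3-dioxin-4-one in xylene (acetylketene transfer) to give 3-[3-methoxy-4-(methoxymethoxy)phenyl]propyl 3-oxobutanoate F6. Regitz diazo transfer with 4-acetamidobenzenesulfonyl azide and Et3N in MeCN would give 3-[3-methoxy-4-(methoxymethoxy)phenyl]propyl 2-diazo-3-oxobutanoate F7. Deacetylation with LiOH in aqueous MeCN would deliver 7, the acetyl group leaving as acetate.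

**Further compounds**
F1 | step 4 | 3-[3-methoxy-4-(methoxymethoxy)phenyl]propanoic acid | COc1cc(CCC(=O)O)ccc1OCOC
F2 | step 4 | (4S)-4-benzyl-3-{3-[3-methoxy-4-(methoxymethoxy)phenyl]propanoyl}-1,3-oxazolidin-2-one | COc1cc(CCC(=O)N2[C@@H](Cc3ccccc3)COC2=O)ccc1OCOC
F3 | step 4 | tert-butyl (3R)-4-[(4S)-4-benzyl-2-oxo-1,3-oxazolidin-3-yl]-3-{[3-methoxy-4-(methoxymethoxy)phenyl]methyl}-4-oxobutanoate | COc1cc(C[C@H](CC(=O)OC(C)(C)C)C(=O)N2[C@@H](Cc3ccccc3)COC2=O)ccc1OCOC
F4 | step 4 | tert-butyl (3R)-3-(hydroxymethyl)-4-[3-methoxy-4-(methoxymethoxy)phenyl]butanoate | COc1cc(C[C@H](CC(=O)OC(C)(C)C)CO)ccc1OCOC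
F5 | step 7 | diethyl [(4S)-4-{[3-methoxy-4-(methoxymethoxy)phenyl]methyl}-2-oxooxolan-3-yl]phosphonate | COc1cc(C[C@H]2COC(=O)C2P(=O)(OCC)OCC)ccc1OCOC
F6 | step 3 | 3-[3-methoxy-4-(methoxymethoxy)phenyl]propyl 3-oxobutanoate | COc1cc(CCCOC(=O)CC(C)=O)ccc1OCOC
F7 | step 3 | 3-[3-methoxy-4-(methoxymethoxy)phenyl]propyl 2-diazo-3-oxobutanoate | COc1cc(CCCOC(=O)C(=[N+]=[N-])C(C)=O)ccc1OCOC
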